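**Assumptions**
- I read the SMILES as 19 CH2 groups between the stereocentre and the ester oxygen. The target is therefore (S)-20-methyldocosyl 2,3-dihydroxybenzoate, C30H52O4. The CIP priorities are long chain > Et > Me > H, which gives S.
- Grignard reagents are made and used in situ. They are not numbered, and each formation plus coupling counts as one step.

## Retrosynthetic overview
1. Disconnect the ester C(alkyl)–O bond to give 2,3-dihydroxybenzoic acid and (S)-20-methyldocosan-1-ol, joined by a protecting-group-free Mitsunobu reaction.
2. Disconnect C12–C13 of the alcohol to give 12-bromododecan-1-ol and an (S)-8-methyldecyl Grignard reagent (Cu-catalysed sp3–sp3 coupling).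
3. Disconnect C6–C7 of the C11 piece to give 1-bromo-6-chlorohexane and (S)-2-methylbutylmagnesium bromide (Br-selective Cu coupling).
4. The only stereocentre is bought in (S)-1-bromo-2-methylbutane and is never touched.
5. No rings are formed. The arene is purchased intact.

## Route

**Step 1**
Reactants: 1, (S)-1-bromo-2-methylbutane; 2, 1-bromo-6-chlorohexane
Product: 3, (S)-1-chloro-8-methyldecane
Conditions: 1 (1.2 equiv), Mg, THF, rt→45 °C. Add the Grignard solution to 2 (1.0 equiv) and Li2CuCl4 (3 mol %) in THF at −10→0 °C for 3 h. Quench with aq NH4Cl, then distil or pass through a pentane silica plug.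
Reagents that add atoms: none beyond the numbered reactants. Compound 2, ClCCCCCCBr, supplies the (CH2)6Cl unit.
Why: This is a Kochi-type Cu-catalysed Grignard–alkyl halide cross-coupling. The primary C–Br bond reacts far faster than C–Cl at ≤0 °C, so the chloride survives as the next handle. The stereocentre is β to magnesium, is not involved, and stays (S).

**Step 2**
Reactants: 3, (S)-1-chloro-8-methyldecane; 4, 12-bromododecan-1-ol
Product: 5, (S)-20-methyldocosan-1-ol
Conditions:
- Flask A: 3 (1.3 equiv), Mg activated with BrCH2CH2Br/I2, THF, reflux, 3 h.
- Flask B: 4 (1.0 equiv), MeMgCl (1.0 equiv), THF, −20 °C, which forms the ClMg-alkoxide.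
- Add Li2CuCl4 (5 mol %) to B, then add A at −20 °C→rt over 12 h. Quench with aq NH4Cl and purify on silica.

Reagents that add atoms: none beyond the numbered reactants. Compound 4, OCCCCCCCCCCCCBr, supplies C1–C12 and the oxygen. MeMgCl only removes the OH proton.
Why: This is a second Kochi-type Cu-catalysed sp3–sp3 coupling, and the count is C10 + C12 = C22 with the methyl at C20. Masking the OH as a non-nucleophilic magnesium alkoxide avoids a protect/deprotect pair. Excess Grignard ends up as hydrocarbons that separate easily from the alcohol, and the stereocentre is seven carbons from the reacting carbon.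

**Step 3**
Reactants: 5, (S)-20-methyldocosan-1-ol; 6, 2,3-dihydroxybenzoic acid
Product: 7, Gentiside B, (S)-20-methyldocosyl 2,3-dihydroxybenzoate
Conditions: 5 (1.0 equiv), 6 (1.5 equiv), PPh3 (1.4 equiv), DIAD (1.4 equiv, added last and dropwise), THF, 0 °C→rt, 12 h, under Ar. Purify on silica with hexane/EtOAc.
Reagents that add atoms: none beyond the numbered reactants. Compound 6, OC(=O)c1cccc(O)c1O, supplies the aroyloxy group. The hydroxyl oxygen of 5 leaves as Ph3P=O.
Why: This is a chemoselective Mitsunobu esterification.
- The carboxylic acid (pKa about 3) is several pKa units more acidic than the phenols, and the 2-OH is hydrogen-bonded to the carbonyl.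
- With the alcohol as limiting reagent, only the carboxylate displaces the primary alkoxyphosphonium ion.
- Substitution occurs at the achiral C1, so C20 stays (S).

## Compound list
| No. | Name | SMILES | Role |
|---|---|---|---|
| 1 | (S)-1-bromo-2-methylbutane | CC[C@H](C)CBr | starting material |
| 2 | 1-bromo-6-chlorohexane | ClCCCCCCBr | starting material |
| 3 | (S)-1-chloro-8-methyldecane | CC[C@H](C)CCCCCCCCl | intermediate |
| 4 | 12-bromododecan-1-ol | OCCCCCCCCCCCCBr | starting material |
| 5 | (S)-20-methyldocosan-1-ol | CC[C@H](C)CCCCCCCCCCCCCCCCCCCO | intermediate |
| 6 | 2,3-dihydroxybenzoic acid | OC(=O)c1cccc(O)c1O | starting material |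
| 7 | Gentiside B, (S)-20-methyldocosyl 2,3-dihydroxybenzoate | CC[C@H](C)CCCCCCCCCCCCCCCCCCCOC(=O)c1cccc(O)c1O | target |

## Summary
Total step count: 3. Longest linear sequence: 3 (1 → 3 → 5 → 7).

The enantiopurity of 7 equals that of commercial 1, so check 1 by rotation or chiral GC before use.

**Steps most likely to fail, with fallbacks**
1. **Step 2.** Grignard formation from the alkyl chloride may be sluggish, and the coupling may suffer in the presence of the alkoxide.
   - Fallback: switch to a B-alkyl Suzuki (alkyl–alkyl) coupling.
   - Convert 3 to the iodide with NaI in acetone.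
   - Hydroborate the TBS ether of dodec-11-en-1-ol with 9-BBN and couple using Pd(OAc)2/PCy3/K3PO4·H2O. Remove the TBS group with TBAF to reach 5.
2. **Step 3.** The free catechol acid may give phenol alkylation, oxidation by the azodicarboxylate, or a difficult purification.
   - Fallback: Steglich esterification (EDC, DMAP) of 5 with 2,3-bis(benzyloxy)benzoic acid, then H2, Pd/C.
   - Alternative: convert 5 to the bromide (Appel reaction) and alkylate the carboxylate of 6 with KHCO3 in DMF.
3. **Step 1.** The Br/Cl selectivity may be imperfect, homocoupling may compete, and residual 2 may be hard to remove.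
   - Fallback: drop the C6 linker and use a single C4 + C18 coupling.
   - Monobrominate 1,18-octadecanediol (48% HBr, toluene, reflux) to give 18-bromooctadecan-1-ol.
   - Couple its magnesium alkoxide directly with (S)-2-methylbutylmagnesium bromide and Li2CuCl4 to give 5.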